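The constants of this flask are hidden, so I take from the runs the one that can be turned into a time.

| setting | midnight | autumn | winter | ochre | green | blue | violet | grey |
|---|---|---|---|---|---|---|---|---|
| solid substrate | 0.090 M | 0.33 M | 1.4 M | 0.40 M | 0.10 M | 0.60 M | 1.2 M | 0.12 M |
| gas phase | 17 mM (held) | 17 mM (held) | 17 mM (held) | 17 mM (held) | 17 mM (held) | 17 mM (held) | 17 mM (held) | 17 mM (held) |
| remark | run made earlier | run made earlier | run made earlier |  |  |  |  |  |
| time |  |  |  | 8.0 min | 8.0 min | 8.0 min | 8.0 min | 8.0 min |

| run | time / min | target / % | solid substrate / % |
|---|---|---|---|
| midnight | 0.667 | 30.2 | 3.3 |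
| midnight | 2.00 | 78.1 | 0 |
| midnight | 4.00 | 82.4 | 1.2 |
| midnight | 6.00 | 82.9 | 1.4 |
| autumn | 0.417 | 5.5 | 85.6 |
| autumn | 1.00 | 14.6 | 62.4 |
| autumn | 2.50 | 44.1 | 8.9 |
| autumn | 6.00 | 55.7 | 0 |
| winter | 0.417 | 1.7 | 96.0 |
| winter | 1.00 | 3.2 | 91.3 |
| winter | 2.50 | 8.8 | 79.4 |
| winter | 6.00 | 18.6 | 49.1 |

(scatter of a reading: 1 percentage point)

- in percentages every species weighs as the solid substrate in it: one side product counts as two
- as a solid, counted per litre of solution: solid substrate
- at the start none of the gas is dissolved
- steps that have been proposed: dissolved gas -> decomposed reagent; starting material + target -> side product; starting material + dissolved gas -> target; solid substrate <-> starting material; gas phase <-> dissolved gas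
- at the start none of the solid substrate is in solution
- what has only dissolved of solid substrate counts as not reacted

In the winter run, with [solid substrate] = 1.4 M, the solid falls to 49.1% by 6.00 min, so 0.119 M min⁻¹ goes into solution. This dissolving rate, the solid entering a litre of solution per minute, is what I carry. But one run proves little, so I read the autumn run at 2.50 min: it gives 0.120 M min⁻¹, about the same at a quarter of the charge. So the rate reads as zero order in the solid in these two runs, and I reckon a flask's clearing time as its charge divided by this rate.

- all flasks from highest to lowest amount of target, in percent of the solid substrate charged, at 8.0 min (ochre / green / blue / violet / grey)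
- the same order at 30 min (ochre / green / blue / violet / grey)
- the amount of target, in percent of the solid substrate charged of the flask you put first, at 8.0 min
- the amount of target, in percent of the solid substrate charged of the flask you put last, at 8.0 min

Blue, with a larger charge than ochre, grey and green, clears by this reckoning at 5.05 min, and ochre, grey and green clear sooner. But I reckon that violet needs 10.1 min, longer than the 8.0 min of the first asked time, so I reckon that violet still holds 20.8% of its solid then.

Clearing is not the end of the target, though. The midnight run reads 3.3% solid and 30.2% target at 0.667 min, reads 78.1% target at 2.00 min, and then goes from 82.4% to 82.9% target, with a scatter of 1 percentage point. By my reckoning blue has 2.95 min after clearing, so I expect the cleared flasks to read the same at both times. I rank them by charge, since the midnight run's 82.9% stands above the autumn run's 55.7%, with violet last and still rising.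

The forecast, reading “The solid dissolves at a steady ~0.12 M/min whatever the loading”, gives green > grey > ochre > blue > violet at 8.0 min and green > grey > ochre > blue > violet at 30 min, with 81% first and 27% last at 8.0 min.

The flask gives green > grey > ochre > blue > violet at 8.0 min and green > grey > ochre > blue > violet at 30 min, with 81.5% first and 24.5% last at 8.0 min.

    dissolved gas → decomposed reagent (k = 0.00670 s⁻¹)
    starting material + target → side product (k = 0.0550 M⁻¹ s⁻¹)
    starting material + dissolved gas → target (k = 1.60 M⁻¹ s⁻¹)
    solid substrate ⇌ starting material, rate k4*(cs4 - [starting material]) while solid is left; crystals form when [starting material] > cs4 (solubility = 0.340 M, k = 0.00710 s⁻¹)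
    gas phase ⇌ dissolved gas, rate k5*(csat - [dissolved gas]) (kL = 0.300 s⁻¹)

Blue reads 42.1% at 8.0 min and 42.1% at 30 min, while violet moves from 24.5% to 27.2%, with 21.0% solid standing at 8.00 min against my 20.8%. The same rate on the neighbouring flask, violet read at 3.0 min, leaves 70.3% solid. That flask holds 70.5% solid and 13.8% target.

The data were generated by integration for substances that don't exist; scatter was added.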